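**Retrosynthetic overview**
- The target is unmasked last from its tri-O-benzyl flavone by hydrogenolysis.
- Ring C, the only ring built, is closed through the O1–C2 bond by iodine-catalysed oxidative oxa-cyclisation of a 2'-hydroxychalcone; rings A and B are bought as benzenes.
- The chalcone comes from a ring A methyl ketone and a ring B aldehyde (Claisen–Schmidt).
- Ring A: the future C6–OMe bond is made by para C–H methoxylation of 2-hydroxy-4,6-bis(benzyloxy)acetophenone (from phloroacetophenone). The free OH that directs this oxidation later closes ring C, which fixes 6-methoxy over 8-methoxy.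
- Ring B: the 2'-OMe bond is made by copper-catalysed methoxylation of 6-bromo-O-benzylvanillin (from O-benzylvanillin).

Assumption: the target is an achiral flavone with no stereocentre, so no enantiocontrol is needed; the only stereo-element on the way is the E alkene of the chalcone.

**Step 1**
Reactants: 1 2,4,6-trihydroxyacetophenone
Product: 2 1-[2,4-bis(benzyloxy)-6-hydroxyphenyl]ethan-1-one
Conditions: BnBr (2.1 equiv), K2CO3 (2.2 equiv), DMF, 0 °C to rt, 12 h
Reagents that add atoms: benzyl bromide, BrCc1ccccc1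
Why: Williamson O-benzylation takes the 4-OH and one of the two equivalent ortho OH groups, while the last ortho OH is hydrogen-bonded to the acetyl carbonyl, is much less nucleophilic and stays free.

**Step 2**
Reactants: 2 1-[2,4-bis(benzyloxy)-6-hydroxyphenyl]ethan-1-one
Product: 4 1-[2,4-bis(benzyloxy)-6-hydroxy-3-methoxyphenyl]ethan-1-one, via quinone monoketal 3 (not isolated)
Conditions: PhI(OAc)2 (2.2 equiv), dry MeOH/CH2Cl2 (4:1), 0 °C, 1 h; then Zn dust (6 equiv), AcOH (10 equiv), 0 °C to rt, 1 h
Reagents that add atoms: methanol, CO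
Why: Proposed new method: a one-flask para C–H methoxylation of a hydrogen-bonded 2-acylphenol, in which PhI(OAc)2 (a trivalent iodine oxidant) exchanges a ligand for the phenol oxygen, methanol attacks the open para carbon (activated by the para oxygen and both flanking benzyloxy groups, the same carbon that Elbs persulfate oxidation hydroxylates), the p-methoxyphenol formed is oxidised again to quinone monoketal 3, and Zn/AcOH reduces 3 with loss of methanol so that both oxidation levels converge on 4; the closest known reaction type is oxidative dearomatisation of phenols to para-quinone monoketals with PhI(OAc)2 in MeOH together with reductive rearomatisation of quinone monoketals, not yet shown as a telescoped para-methoxylation on a phloroglucinol-type 2-acylphenol.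

**Step 3**
Reactants: 5 4-(benzyloxy)-3-methoxybenzaldehyde
Product: 6 4-(benzyloxy)-2-bromo-5-methoxybenzaldehyde
Conditions: Br2 (1.1 equiv), NaOAc (1.2 equiv), AcOH, rt, 4 h
Reagents that add atoms: bromine, BrBr
Why: Electrophilic aromatic bromination goes para to the methoxy group, as with veratraldehyde, because the donation of the 4-alkoxy group is tied up in conjugation with the formyl group.

**Step 4**
Reactants: 6 4-(benzyloxy)-2-bromo-5-methoxybenzaldehyde
Product: 7 4-(benzyloxy)-2,5-dimethoxybenzaldehyde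
Conditions: NaOMe (4 equiv, 25 wt% in MeOH), CuBr (15 mol%), DMF, 110 °C, 4 h
Reagents that add atoms: sodium methoxide, [Na+].[O-]C
Why: Copper-catalysed Ullmann-type C–O coupling replaces the bromide, which is activated by the ortho formyl group, with methoxide and leaves the benzyl ether untouched.

**Step 5**
Reactants: 4 1-[2,4-bis(benzyloxy)-6-hydroxy-3-methoxyphenyl]ethan-1-one; 7 4-(benzyloxy)-2,5-dimethoxybenzaldehyde
Product: 8 (E)-1-[2,4-bis(benzyloxy)-6-hydroxy-3-methoxyphenyl]-3-[4-(benzyloxy)-2,5-dimethoxyphenyl]prop-2-en-1-one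
Conditions: KOH (10 equiv, 50% aq.), EtOH, rt, 48 h; then dilute HCl to pH 4
Reagents that add atoms: none
Why: Claisen–Schmidt aldol condensation of the methyl ketone enolate with the non-enolisable aldehyde, followed by E1cB dehydration, gives the thermodynamically favoured E enone.

**Step 6**
Reactants: 8 (E)-1-[2,4-bis(benzyloxy)-6-hydroxy-3-methoxyphenyl]-3-[4-(benzyloxy)-2,5-dimethoxyphenyl]prop-2-en-1-one
Product: 10 5,7-bis(benzyloxy)-2-[4-(benzyloxy)-2,5-dimethoxyphenyl]-6-methoxy-4H-chromen-4-one, via racemic flavanone 9 (not isolated)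
Conditions: I2 (10 mol%), DMSO, 120 °C, 3 h; aq. Na2S2O3 work-up
Reagents that add atoms: none
Why: Iodine-catalysed oxidative cyclisation, in which oxa-Michael addition of the one free phenol to the enone forms the O1–C2 bond of ring C (flavanone 9) and I2/DMSO dehydrogenates it to the flavone, with DMSO as terminal oxidant reoxidising HI to I2.

**Step 7**
Reactants: 10 5,7-bis(benzyloxy)-2-[4-(benzyloxy)-2,5-dimethoxyphenyl]-6-methoxy-4H-chromen-4-one
Product: 11 5,7-dihydroxy-2-(4-hydroxy-2,5-dimethoxyphenyl)-6-methoxy-4H-chromen-4-one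
Conditions: H2 (1 atm), Pd/C (10 wt% Pd, 10 mol%), THF/MeOH (1:1), rt, 6 h
Reagents that add atoms: none
Why: Catalytic hydrogenolysis cleaves the three benzyl aryl ethers, while the methyl ethers and the vinylogous-ester C2=C3 bond of the flavone are inert under these mild conditions.

**Compound list**
1 | 1-(2,4,6-trihydroxyphenyl)ethan-1-one (2,4,6-trihydroxyacetophenone) | CC(=O)c1c(O)cc(O)cc1O | starting material
2 | 1-[2,4-bis(benzyloxy)-6-hydroxyphenyl]ethan-1-one | CC(=O)c1c(O)cc(OCc2ccccc2)cc1OCc1ccccc1 | intermediate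
3 | 2-acetyl-3,5-bis(benzyloxy)-4,4-dimethoxycyclohexa-2,5-dien-1-one (quinone monoketal) | CC(=O)C1=C(OCc2ccccc2)C(OC)(OC)C(OCc2ccccc2)=CC1=O | intermediate
4 | 1-[2,4-bis(benzyloxy)-6-hydroxy-3-methoxyphenyl]ethan-1-one | CC(=O)c1c(O)cc(OCc2ccccc2)c(OC)c1OCc1ccccc1 | intermediate
5 | 4-(benzyloxy)-3-methoxybenzaldehyde (O-benzylvanillin) | COc1cc(C=O)ccc1OCc1ccccc1 | starting material
6 | 4-(benzyloxy)-2-bromo-5-methoxybenzaldehyde | COc1cc(C=O)c(Br)cc1OCc1ccccc1 | intermediate
7 | 4-(benzyloxy)-2,5-dimethoxybenzaldehyde | COc1cc(C=O)c(OC)cc1OCc1ccccc1 | intermediate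
8 | (E)-1-[2,4-bis(benzyloxy)-6-hydroxy-3-methoxyphenyl]-3-[4-(benzyloxy)-2,5-dimethoxyphenyl]prop-2-en-1-one | COc1cc(/C=C/C(=O)c2c(O)cc(OCc3ccccc3)c(OC)c2OCc2ccccc2)c(OC)cc1OCc1ccccc1 | intermediate
9 | 5,7-bis(benzyloxy)-2-[4-(benzyloxy)-2,5-dimethoxyphenyl]-6-methoxy-2,3-dihydro-4H-chromen-4-one (racemic flavanone) | COc1cc(C2CC(=O)c3c(OCc4ccccc4)c(OC)c(OCc4ccccc4)cc3O2)c(OC)cc1OCc1ccccc1 | intermediate
10 | 5,7-bis(benzyloxy)-2-[4-(benzyloxy)-2,5-dimethoxyphenyl]-6-methoxy-4H-chromen-4-one | COc1cc(-c2cc(=O)c3c(OCc4ccccc4)c(OC)c(OCc4ccccc4)cc3o2)c(OC)cc1OCc1ccccc1 | intermediate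
11 | 5,7-dihydroxy-2-(4-hydroxy-2,5-dimethoxyphenyl)-6-methoxy-4H-chromen-4-one | COc1cc(-c2cc(=O)c3c(O)c(OC)c(O)cc3o2)c(OC)cc1O | target

**Step count and risks**
Total steps: 7. Longest linear sequence: 5 (steps 1, 2, 5, 6, 7; the ring B branch through steps 3, 4, 5, 6, 7 is equally long).

The three steps most likely to fail:

Step 2 (the proposed new para-methoxylation). Risks are ortho attack of methanol, exchange of a benzyloxy group for methoxy at the ketal stage, quinone formation if water is present, and slow ligand exchange of the hydrogen-bonded phenol. The fallback uses known chemistry and sets out from 2. Elbs persulfate oxidation (K2S2O8, aq. KOH/pyridine, rt) gives potassium 3-acetyl-2,6-bis(benzyloxy)-4-hydroxyphenyl sulfate F1. Hydrolysis with dilute HCl at 50 °C gives 1-[2,4-bis(benzyloxy)-3,6-dihydroxyphenyl]ethan-1-one F2. MeI (1.05 equiv) with K2CO3 in acetone then methylates only the non-chelated hydroxyl, and the route is rejoined at 4.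

Step 5 (Claisen–Schmidt condensation). The ketone is flanked by two ortho substituents and the aldehyde is very electron-rich, so conversion may be slow and retro-aldol or premature flavanone formation may intervene. The fallback sets out from 7 and 4 and replaces the chalcone by a 1,3-diketone. Aldehyde 7 is oxidised with I2/KOH in MeOH at 0 °C to methyl 4-(benzyloxy)-2,5-dimethoxybenzoate F3. The lithium dianion of 4 (LiHMDS, 3.5 equiv, THF, −78 °C to rt) is acylated by F3 in a crossed Claisen condensation to give 1-[2,4-bis(benzyloxy)-6-hydroxy-3-methoxyphenyl]-3-[4-(benzyloxy)-2,5-dimethoxyphenyl]propane-1,3-dione F4. Cyclodehydration of F4 (TsOH·H2O cat., toluene, 80 °C) closes ring C, and the route is rejoined at 10, bypassing 8 and step 6.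

Step 1 (selective bis-benzylation). Tri-O-benzylation and C-benzylation of the phloroglucinol ring compete and can depress the yield. The fallback sets out from 1. Exhaustive benzylation (BnBr 3.5 equiv, K2CO3, DMF, 80 °C) gives 1-[2,4,6-tris(benzyloxy)phenyl]ethan-1-one F5. Chelation-controlled cleavage of one benzyl ether ortho to the carbonyl with MgBr2·OEt2 (1.2 equiv, toluene/Et2O, reflux) then rejoins the route at 2.

**Further compounds**
F1 | step 2 | potassium 3-acetyl-2,6-bis(benzyloxy)-4-hydroxyphenyl sulfate | CC(=O)c1c(O)cc(OCc2ccccc2)c(OS(=O)(=O)[O-])c1OCc1ccccc1.[K+]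
F2 | step 2 | 1-[2,4-bis(benzyloxy)-3,6-dihydroxyphenyl]ethan-1-one | CC(=O)c1c(O)cc(OCc2ccccc2)c(O)c1OCc1ccccc1
F3 | step 5 | methyl 4-(benzyloxy)-2,5-dimethoxybenzoate | COC(=O)c1cc(OC)c(OCc2ccccc2)cc1OC
F4 | step 5 | 1-[2,4-bis(benzyloxy)-6-hydroxy-3-methoxyphenyl]-3-[4-(benzyloxy)-2,5-dimethoxyphenyl]propane-1,3-dione | COc1cc(C(=O)CC(=O)c2c(O)cc(OCc3ccccc3)c(OC)c2OCc2ccccc2)c(OC)cc1OCc1ccccc1
F5 | step 1 | 1-[2,4,6-tris(benzyloxy)phenyl]ethan-1-one | CC(=O)c1c(OCc2ccccc2)cc(OCc2ccccc2)cc1OCc1ccccc1
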